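**Structural features**

The target is a 3a,4,5,7a-tetrahydro-1H-indene (indene numbering throughout): cyclohexene ring A (C3a, C4, C5, C6=C7, C7a) is trans-fused through C3a–C7a to cyclopentene ring B (C1, C2=C3), and both ring alkenes are trisubstituted and methyl-bearing (C7, C3). Five stereocentres stand in a row, C1–C7a–C3a–C4–C5. C4 and C5 are adjacent quaternary carbons with cis methyl groups; C4 carries the free acid and C5 the (1E,3E)-2-methyl-4-phenylbuta-1,3-dienyl chain. The C3 arm of ring B is cis to the C4 methyl, the fusion hydrogens are trans, and the C1 methyl is cis to H-7a; none of C1, C3a and C7a can be epimerised in the target, so each has to be set kinetically or by a reagent. Fragile groups are the aryl-conjugated diene (electrophilic halogen, peroxy acids, strong acid), the two ring alkenes, and the hindered acid, which sits γ,δ to C6=C7 and would lactonise under protic acid. The real difficulty is to build the vicinal quaternary pair, relate the three tertiary centres to it, and place the ring B alkene exactly at C2=C3 beside the trans fusion. The key step uses the fact that C2 and C3 are bonded only to each other, to C1 and to C3a: a sulfonyl group inserted between them gives a thiane S,S-dioxide (S, C2, C1, C7a, C3a, C3) that two C–S alkylations can close, and loss of SO2 then writes the alkene at C2=C3 and nowhere else.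

**Logic of the disconnections**

34 ⇐ 32 (through 33). The C2=C3 bond is cut and SO2 is put back between C2 and C3, with chlorine on C2. A regiodefined cyclopentene becomes a saturated six-membered ring with no new stereochemical demand. The forward step must deprotonate C3 next to a carboxylate and must not touch C1, C3a or C7a.

32 ⇐ 31 ⇐ 30. The C2–Cl bond and the ester on the C4 carboxyl are removed. Chlorine is placed last, on a sulfonyl carbanion, so that no electrophilic chlorine and no peroxide ever meets the diene. The forward step needs kinetic deprotonation at the C2 methylene in preference to the C3 methine, and monochlorination.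

30 ⇐ 28 + 29, and 28 ⇐ 26 + 27. The two alkenes of the side chain are cut in turn, each by a carbonyl olefination that gives the E isomer. The chain is attached only after the sulfone exists. The forward steps need a stabilised ylide to add to the neopentyl aldehyde 26 without a free alkoxide building up beside the C4 ester.

26 ⇐ 25 ⇐ 23 (through 24). The aldehyde is traced to a primary alcohol and the hydroxy ester to a γ-lactone. The lactone stores C4 at the acid level and C5 at the alcohol level. The forward step must open it and oxidise before it can close again.

23 ⇐ 22 ⇐ 20 (through 21) ⇐ 19. The S–O bonds are removed, then both C–S bonds (C2–S and C3–S) are cut to a dimesylate and a 1,5-diol. The thiane comes from two SN2 alkylations of sulfide. The forward steps need substitution (not elimination) at the secondary C3, and S-oxidation that spares C6=C7.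

19 ⇐ 18. The C7–CH3 bond is cut to an enol triflate, which fixes the ring A alkene at C6=C7 by the regiochemistry of enolisation.

18 ⇐ 16 (through 17) ⇐ 15. The C3 hydroxyl is traced to an acetyl group and this to an isopropenyl group; the C2 hydroxyl is traced to an acyl oxazolidinone; the enol triflate comes from the C7 ketone. One ozonolysis–reduction delivers the diol. Ozone must spare the electron-poor enol triflate, and the base must enolise toward C6.

15 ⇐ 14. The C1–CH3 bond is cut. The auxiliary on C2 sets C1 regardless of the ring.

14 ⇐ 10 + 12 (through 13), and 12 ⇐ 11. The C3a–C3 and C7a–C1 bonds are cut, returning to an enone. Conjugate addition and enolate alkylation set C3a and C7a. The cis-fused lactone must steer the nucleophile to the methyl face, and the enolate must be C-alkylated.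

10 ⇐ 9 ⇐ 6 (through 7 and 8). Oxidation levels are adjusted and the lactone is moved from C5/C7 to C4/C5. This frees the C7 oxygen for the enone and gives the cis-fused bicycle needed for facial control. The forward step needs reduction of a lactone beside a hindered ester.

6 ⇐ 5 ⇐ 4. The C7–O bond and the alkene position are traced to the symmetrical ring alkene. The free acid on C5 decides which alkene carbon is oxygenated.

4 ⇐ 3. One acyl C–O bond is cut. A single desymmetrising alcoholysis fixes the absolute configuration of C4 and C5 and tells the two carboxyl carbons apart.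

3 ⇐ 1 + 2. The C3a–C4 and C5–C6 bonds are cut (Diels–Alder). The Z-alkene of 1 delivers the cis quaternary pair.

**Other disconnections considered**

Alternative 1: The cut is through C3a–C4 and C5–C6 with a carbonyl kept at C7. In the forward sense 1 would add the 1-amino-3-siloxydiene A1, which carries a C2-symmetric 2,5-diphenylpyrrolidine, and acidic work-up would expel the amine to give enone anhydride A2.
- In favour: the very electron-rich diene should overcome the low reactivity of the tetrasubstituted dienophile, and one step would give the ring A enone with both quaternary centres.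
- Against: the amine-bearing centre is erased, so the enantiomeric purity of A2 would depend on the facial bias of A1 and also on the endo/exo ratio. The two anhydride carbonyls (future C4 acid and C5 chain) stay undifferentiated, and an anhydride is a poor companion for cuprates, hydrides and sulfide. Ring B is not addressed.
- Comparison: structurally it rests on the same cycloaddition logic for the cis methyls as the chosen plan, and on that point it is the equal. In step economy it is the better, since the chosen plan needs five further steps from 3 to reach 10. Mechanistically the chosen plan gains both absolute configuration and carbonyl differentiation from one alcoholysis, which A2 would still lack. A2 could feed the same sulfur endgame.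

Alternative 2: The cut is through C3a–C4 and C7–C7a. In the forward sense pyrone A3 would add the (E)-enone A4 across its C3 and C6 to give the endo bridged lactone A5.
- In favour: it is convergent. C3a and C7a would come from the trans dienophile, C1 from the stereocentre already in A4, and C4 from the endo rule. The acetyl and butenyl groups of A5 are the C3 and C1–C2 units of the diol that a thiane needs, one ozonolysis–reduction away. The lactone bridge serves as protected carboxyl and as allylic leaving group for a later methyl delivery to C5.
- Against: an alkylated 2-pyrone and a singly activated, β-branched dienophile would need forcing conditions, under which A5 could lose CO2. Endo/exo and π-facial selectivity with respect to the allylic centre of A4 are not assured. The stereocentre of A4 is doubly allylic and prone to isomerise. The C5 quaternary centre is postponed.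
- Comparison: in convergence and step count this plan is the better, and taking C1 from a fragment is simpler than the auxiliary used here. The chosen plan spreads its risk over several conventional ionic steps, whereas this one concentrates it in one demanding pericyclic step.

Alternative 3: The cut is at the C5–CH3 bond, seen as the C5–CH2 bond of a cyclopropane. In the forward sense a Simmons–Smith reaction (Et2Zn, CH2I2) on allylic alcohol A6 would deliver CH2 to C5=C6 syn to the C7 hydroxyl, giving A7. Later cleavage of the C6–CH2 bond would unveil the C5 methyl.
- In favour: zinc-alkoxide-directed delivery is among the most predictable ways to set a quaternary centre next to another one, and it should ignore the undirected ring B alkene.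
- Against: it presupposes ring B, the C4 centre and a C7 carbinol of the right configuration. It costs an oxidation, a reductive ring opening and a ketone-to-methylalkene sequence for one methyl group. It offers no construction of ring B.
- Comparison: the stereochemical predictability of this single step is equal to or better than that of any step of the chosen plan. The chosen plan gets the cis C4/C5 pair at the outset from 1 and is the more economical for that problem. Mechanistically this is a concerted methylene transfer used as a stereochemical relay, whereas the chosen key step is a skeletal contraction that fixes regiochemistry.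

Key step: step 22

Remark: atom labels C1–C7a are the indene positions of the target and are kept for every intermediate.
Remark: precursor 32 and product 34 were checked atom by atom and centre by centre against the target and need no correction; what is changed is the design around 32: chlorine is put on C2 by carbanion chlorination of the sulfone, and sulfur is oxidised before the diene exists, so that neither electrophilic chlorine nor a peroxide meets the diene.
Remark: C3 is expected as a mixture of epimers from step 11 on; one epimer is drawn in 18–33 and both converge in step 22.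

**Route**

Step 1
Reactants: 1 2,3-dimethylmaleic anhydride; 2 buta-1,3-diene
Product: 3 meso cis-1,2-dimethylcyclohex-4-ene-1,2-dicarboxylic anhydride
Conditions: 2 (excess), hydroquinone (cat.), toluene, sealed vessel, 180 °C
Reagents that add atoms: none
Why: Thermal Diels–Alder reaction; suprafacial addition across the Z-alkene of 1 fixes the two methyl groups (future C4 and C5) cis, and the adduct is meso, so absolute configuration is still open.

Step 2
Reactants: 3
Product: 4 (1S,2R)-2-(methoxycarbonyl)-1,2-dimethylcyclohex-4-ene-1-carboxylic acid (ester on C4, acid on C5)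
Conditions: quinine (1.1 equiv), MeOH (3 equiv), toluene, −50 → −20 °C; aq. HCl work-up
Reagents that add atoms: methanol, CO
Why: Alkaloid-mediated desymmetrising alcoholysis of a meso anhydride, in which the quinuclidine nitrogen acts as general base and delivers methanol to one enantiotopic carbonyl; by analogy with the unmethylated tetrahydrophthalic anhydride, quinine should place the ester on the future C4, which sets the absolute configuration of both quaternary centres and differentiates the two carboxyl carbons at once.

Step 3
Reactants: 4
Product: 5 iodolactone methyl 4-iodo-1,2-dimethyl-7-oxo-6-oxabicyclo[3.2.1]octane-2-carboxylate (lactone O on C7 on the carboxyl face; I on C7a trans to it)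
Conditions: I2, KI, NaHCO3, THF–H2O, 0 °C → rt, dark
Reagents that add atoms: iodine, II
Why: Iodolactonisation; the C5 carboxylate opens the iodonium ion anti at the alkene carbon 1,3 to it (γ-lactone, the only closure open to an axial carboxylate on a cyclohexene), so oxygen goes regiospecifically to C7 and iodine to C7a.

Step 4
Reactants: 5
Product: 6 bridged allylic lactone methyl 1,2-dimethyl-7-oxo-6-oxabicyclo[3.2.1]oct-3-ene-2-carboxylate (C7a=C3a)
Conditions: DBU, toluene, 90 °C
Reagents that add atoms: none
Why: E2 dehydroiodination; only a C3a hydrogen can be antiperiplanar to the C7a–I bond (H-7 is syn to iodine), so the alkene forms at C7a=C3a, allylic to the C7 oxygen.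

Step 5
Reactants: 6
Product: 9 cis-fused hydroxy lactone 5-hydroxy-3a,7a-dimethyl-3a,4,5,7a-tetrahydro-2-benzofuran-1(3H)-one, via lactol 7 (not isolated), via diol ester 8 (not isolated)
Conditions: i-Bu2AlH (1.1 equiv), CH2Cl2, −78 °C; MeOH, then NaBH4, 0 °C; aq. HCl, then TsOH (cat.), CH2Cl2, rt
Reagents that add atoms: none
Why: A lactone is reduced faster than the doubly neopentyl methyl ester, the lactol stage stops over-reduction, borohydride reduces the ring-opened hydroxy aldehyde, and the CH2OH on C5 then closes onto the cis ester on C4 (γ-lactonisation with loss of methanol); C5 ends at the alcohol level, C4 at the acid level and the C7 hydroxyl is free.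

Step 6
Reactants: 9
Product: 10 enone lactone 3a,7a-dimethyl-3a,4-dihydro-2-benzofuran-1,5(3H,7aH)-dione (C7 ketone, C7a=C3a)
Conditions: MnO2 (excess), CH2Cl2, rt
Reagents that add atoms: none
Why: Selective oxidation of a secondary allylic alcohol by MnO2; the lactone and both quaternary centres are untouched.

Step 7
Reactants: 11 (S)-4-benzyl-1,3-oxazolidin-2-one
Product: 12 (S)-4-benzyl-3-(bromoacetyl)-1,3-oxazolidin-2-one
Conditions: n-BuLi, THF, −78 °C; BrCH2COBr, −78 → 0 °C
Reagents that add atoms: bromoacetyl bromide, O=C(Br)CBr
Why: N-Acylation of the lithiated oxazolidinone by the acid bromide, which reacts far faster at the acyl carbon than at the CH2Br carbon.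

Step 8
Reactants: 10; 12
Product: 14 imide ketone (C3a isopropenyl cis to the C4 methyl; C7a CH2C(O)-oxazolidinone trans to it; C7 ketone), via magnesium enolate 13 (not isolated)
Conditions: CH2=C(Me)MgBr (2.2 equiv), CuBr·SMe2 (1.1 equiv), THF, −78 °C; then 12, DMPU, −78 → −20 °C
Reagents that add atoms: isopropenylmagnesium bromide, CC(=C)[Mg]Br
Why: Cuprate conjugate addition followed by enolate alkylation with an α-halo carbonyl electrophile; the nucleophile should enter C3a on the convex face of the cis-fused bicycle, anti to the lactone ring and antiperiplanar to the C4–acyl bond (hence cis to the C4 methyl), and the regiodefined enolate is alkylated at C7a anti to the new group, the trans arrangement also being the thermodynamic one at this epimerisable centre.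

Step 9
Reactants: 14
Product: 15 C1-methylated imide ketone ((S) at C1)
Conditions: NaN(SiMe3)2 (1.05 equiv), THF, −78 °C; MeI, −78 → −40 °C
Reagents that add atoms: iodomethane, CI
Why: Evans alkylation; the imide CH2 is markedly more acidic than the ketone α-hydrogens, so the chelated Z-enolate forms selectively and iodomethane enters opposite the benzyl group, which with the (S)-auxiliary gives the C1 configuration of the target independently of the ring.

Step 10
Reactants: 15
Product: 16 enol triflate (C6=C7–OTf)
Conditions: KN(SiMe3)2, THF, −78 °C; PhNTf2, −78 → 0 °C
Reagents that add atoms: N-phenylbis(trifluoromethanesulfonimide), O=S(=O)(N(c1ccccc1)S(=O)(=O)C(F)(F)F)C(F)(F)F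
Why: Kinetic enolisation at the C6 methylene (H-7a is tertiary and shielded, and the α-branched imide resists deprotonation because of allylic 1,3-strain in its enolate) and O-sulfonylation; this fixes the later ring A alkene at C6=C7.

Step 11
Reactants: 16
Product: 18 diol enol triflate (secondary OH on C3; primary OH on C2), via methyl ketone 17 (not isolated)
Conditions: O3, CH2Cl2–MeOH, −78 °C, stopped when the 1,1-disubstituted alkene is consumed; Me2S; then LiBH4, THF–MeOH, 0 °C
Reagents that add atoms: ozone, [O-][O+]=O
Why: Ozonolysis is electrophilic and should cleave the electron-rich isopropenyl group while sparing the electron-poor enol triflate; LiBH4 then reduces the C3 ketone and reductively removes the oxazolidinone to give the C2 alcohol, with the doubly neopentyl lactone and the triflate expected to survive at 0 °C; C3 forms as an epimer mixture, which does not matter.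

Step 12
Reactants: 18
Product: 19 diol with the C6=C7 methyl alkene
Conditions: (MeBO)3, Pd(PPh3)4 (5 mol %), K2CO3, 1,4-dioxane, 95 °C
Reagents that add atoms: trimethylboroxine, CB1OB(C)OB(C)O1
Why: Suzuki–Miyaura methylation of an enol triflate; the coupling is stereoretentive at the alkene and tolerates free hydroxyl groups and the lactone.

Step 13
Reactants: 19
Product: 20 dimesylate
Conditions: MsCl, Et3N, CH2Cl2, 0 °C
Reagents that add atoms: methanesulfonyl chloride, CS(=O)(=O)Cl
Why: Sulfonylation through the sulfene is fast even at the hindered secondary C3 hydroxyl; no stereocentre is affected.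

Step 14
Reactants: 20
Product: 22 lactone-fused thiane, via thiolate 21 (not isolated)
Conditions: Na2S·9H2O (1.2 equiv), EtOH–DMF, 50 °C
Reagents that add atoms: sodium sulfide, [Na+].[Na+].[S-2]
Why: Double SN2 alkylation of sulfide; the primary C2 mesylate reacts first and the resulting thiolate closes the six-membered ring at C3 (6-exo-tet) with inversion, the soft weakly basic thiolate favouring substitution over elimination; the C3 configuration is immaterial.

Step 15
Reactants: 22
Product: 23 thiane S,S-dioxide
Conditions: (NH4)6Mo7O24·4H2O (10 mol %), 30% H2O2, EtOH, 0 °C → rt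
Reagents that add atoms: hydrogen peroxide, OO
Why: Molybdate-catalysed peroxide oxidation takes a sulfide to the sulfone much faster than it epoxidises an isolated trisubstituted alkene, and at this stage the sensitive diene is not yet present.

Step 16
Reactants: 23
Product: 25 hydroxy allyl ester (C4 CO2-allyl; C5 CH2OH), via lithium carboxylate 24 (not isolated)
Conditions: LiOH (1.1 equiv), THF–H2O, 50 °C; evaporate; NaHCO3, allyl bromide, DMF, rt
Reagents that add atoms: lithium hydroxide, [Li+].[OH-]; allyl bromide, C=CCBr
Why: Saponification of the γ-lactone and O-alkylation of the carboxylate, which is the only nucleophile strong enough under these conditions; the ester prevents relactonisation once the alcohol is oxidised, and 25 is used at once.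

Step 17
Reactants: 25
Product: 26 aldehyde allyl ester (C5 CHO)
Conditions: Dess–Martin periodinane, NaHCO3, CH2Cl2, 0 °C → rt
Reagents that add atoms: none
Why: Dess–Martin oxidation of a neopentyl primary alcohol under buffered, non-epimerising conditions; the aldehyde has no α-hydrogen and the sulfone and alkene are inert.

Step 18
Reactants: 26; 27 2-(triphenylphosphoranylidene)propanal
Product: 28 (E)-enal (C5–CH=C(CH3)–CHO)
Conditions: toluene, 100 °C
Reagents that add atoms: none
Why: Wittig reaction of a stabilised ylide, which proceeds through an oxaphosphetane without a free alkoxide that could attack the neighbouring ester and gives the E-trisubstituted alkene (C5 trans to the formyl group) under thermodynamic control of the addition.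

Step 19
Reactants: 28; 29 diethyl benzylphosphonate
Product: 30 (E,E)-diene allyl ester sulfone
Conditions: 29, NaH, THF, 0 °C; then 28, 0 °C → rt
Reagents that add atoms: none
Why: Horner–Wadsworth–Emmons reaction of a benzylphosphonate anion with an enal gives the E-styrenyl alkene; the phosphonate anion is too weak a base to deprotonate the sulfone.

Step 20
Reactants: 30
Product: 31 2-chloro sulfone allyl ester (Cl on C2, equatorial)
Conditions: LiN(i-Pr)2 (1.1 equiv), THF, −78 °C; transferred into C2Cl6, THF, −78 °C
Reagents that add atoms: hexachloroethane, ClC(Cl)(Cl)C(Cl)(Cl)Cl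
Why: α-Sulfonyl carbanion chlorination; kinetic deprotonation takes place at the C2 methylene and not at the more hindered C3 methine, the ester has no α-hydrogen, and inverse addition to excess hexachloroethane limits dichlorination; the equatorial carbanion should give equatorial chlorine.

Step 21
Reactants: 31
Product: 32 2-chloro sulfone acid (Ramberg–Bäcklund precursor)
Conditions: Pd(PPh3)4 (5 mol %), morpholine, THF, rt
Reagents that add atoms: none
Why: Tsuji–Trost deallylation; the π-allyl palladium intermediate is captured by morpholine under neutral conditions that leave the α-chloro sulfone (inert to SN2 and to weak bases) and the diene alone.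

Step 22
Reactants: 32
Product: 34 27-nor-zyggomphic acid B, via episulfone 33 (not isolated)
Conditions: KOt-Bu (4 equiv), THF–t-BuOH, 0 °C → rt; then aq. citric acid
Reagents that add atoms: none
Why: tert-Butoxide first forms the potassium carboxylate and then removes the proton at C3, α′ to the sulfonyl group. The carbanion displaces chloride at C2 in an intramolecular SN2 reaction (1,3-elimination, 3-exo-tet) to give the thiirane S,S-dioxide 33, and cheletropic loss of SO2 forms the C2=C3 π-bond; this is the Ramberg–Bäcklund reaction, and the closest known case is the conversion of 2-halothiane 1,1-dioxides into cyclopentenes. Ring B is thus closed by the C2–C3 bond made in the 3-exo-tet step, the six-membered sulfur ring contracting to the five-membered carbocycle. No stereocentre is created, because C2 and C3 both become trigonal, so the C3 epimer mixture and the C2 configuration are irrelevant. The equatorial chlorine and a freely inverting carbanion at C3 allow the W-shaped arrangement that the displacement prefers. The only selectivity needed is regiochemical and the position of sulfur secures it. C1, C3a and C7a are β to sulfur, carry no acidifying group and keep their configuration, and the product has no doubly allylic hydrogen through which the new alkene could migrate. Acidification of the potassium salt gives 34 with no further step.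

**Compound list**

1 | 2,3-dimethylmaleic anhydride | CC1=C(C)C(=O)OC1=O | starting material
2 | buta-1,3-diene | C=CC=C | starting material
3 | meso cis-1,2-dimethylcyclohex-4-ene-1,2-dicarboxylic anhydride | C[C@@]12CC=CC[C@]1(C)C(=O)OC2=O | intermediate
4 | (1S,2R)-2-(methoxycarbonyl)-1,2-dimethylcyclohex-4-ene-1-carboxylic acid (ester on C4, acid on C5) | COC(=O)[C@]1(C)CC=CC[C@]1(C)C(=O)O | intermediate
5 | methyl 4-iodo-1,2-dimethyl-7-oxo-6-oxabicyclo[3.2.1]octane-2-carboxylate (lactone O on C7, I on C7a trans to O) | COC(=O)[C@]1(C)C[C@@H](I)[C@H]2C[C@]1(C)C(=O)O2 | intermediate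
6 | methyl 1,2-dimethyl-7-oxo-6-oxabicyclo[3.2.1]oct-3-ene-2-carboxylate (C7a=C3a) | COC(=O)[C@]1(C)C=C[C@H]2C[C@]1(C)C(=O)O2 | intermediate
7 | bridged lactol (7-hydroxy analogue of 6, anomers) | COC(=O)[C@]1(C)C=C[C@H]2C[C@]1(C)C(O)O2 | intermediate (not isolated)
8 | methyl 4-hydroxy-6-(hydroxymethyl)-1,6-dimethylcyclohex-2-ene-1-carboxylate (OH and CH2OH cis to the ester) | COC(=O)[C@]1(C)C=C[C@H](O)C[C@]1(C)CO | intermediate (not isolated)
9 | cis-fused hydroxy lactone, 5-hydroxy-3a,7a-dimethyl-3a,4,5,7a-tetrahydro-2-benzofuran-1(3H)-one (C=O on C4, OCH2 on C5, C7 OH on the lactone face) | O=C1OC[C@@]2(C)C[C@@H](O)C=C[C@@]12C | intermediate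
10 | enone lactone, 3a,7a-dimethyl-3a,4-dihydro-2-benzofuran-1,5(3H,7aH)-dione | O=C1OC[C@@]2(C)CC(=O)C=C[C@@]12C | intermediate
11 | (S)-4-benzyl-1,3-oxazolidin-2-one | O=C1N[C@@H](Cc2ccccc2)CO1 | starting material
12 | (S)-4-benzyl-3-(bromoacetyl)-1,3-oxazolidin-2-one | O=C(CBr)N1[C@@H](Cc2ccccc2)COC1=O | intermediate
13 | bromomagnesium enolate (C7–O–MgBr, C7=C7a; C3a isopropenyl cis to the C4 methyl) | C=C(C)[C@H]1C=C(O[Mg]Br)C[C@]2(C)COC(=O)[C@@]21C | intermediate (not isolated)
14 | imide ketone (C3a isopropenyl; C7a CH2C(O)-oxazolidinone trans to it; C7 ketone; fused lactone) | C=C(C)[C@H]1[C@H](CC(=O)N3[C@@H](Cc4ccccc4)COC3=O)C(=O)C[C@]2(C)COC(=O)[C@@]21C | intermediate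
15 | C1-methylated imide ketone ((S) at C1) | C=C(C)[C@H]1[C@H]([C@H](C)C(=O)N3[C@@H](Cc4ccccc4)COC3=O)C(=O)C[C@]2(C)COC(=O)[C@@]21C | intermediate
16 | enol triflate (C6=C7–OTf) | C=C(C)[C@H]1[C@H]([C@H](C)C(=O)N3[C@@H](Cc4ccccc4)COC3=O)C(OS(=O)(=O)C(F)(F)F)=C[C@]2(C)COC(=O)[C@@]21C | intermediate
17 | C3a-acetyl enol triflate | CC(=O)[C@H]1[C@H]([C@H](C)C(=O)N3[C@@H](Cc4ccccc4)COC3=O)C(OS(=O)(=O)C(F)(F)F)=C[C@]2(C)COC(=O)[C@@]21C | intermediate (not isolated)
18 | diol enol triflate (C3 secondary OH, one epimer drawn; C2 primary OH) | C[C@H](O)[C@H]1[C@H]([C@H](C)CO)C(OS(=O)(=O)C(F)(F)F)=C[C@]2(C)COC(=O)[C@@]21C | intermediate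
19 | diol with C6=C7 methyl alkene | C[C@H](O)[C@H]1[C@H]([C@H](C)CO)C(C)=C[C@]2(C)COC(=O)[C@@]21C | intermediate
20 | dimesylate | C[C@H](OS(C)(=O)=O)[C@H]1[C@H]([C@H](C)COS(C)(=O)=O)C(C)=C[C@]2(C)COC(=O)[C@@]21C | intermediate
21 | sodium thiolate monomesylate (S on C2) | C[C@H](OS(C)(=O)=O)[C@H]1[C@H]([C@H](C)C[S-])C(C)=C[C@]2(C)COC(=O)[C@@]21C.[Na+] | intermediate (not isolated)
22 | lactone-fused thiane (S between C2 and C3; trans ring fusion) | CC1=C[C@]2(C)COC(=O)[C@]2(C)[C@H]3[C@@H](C)SC[C@@H](C)[C@H]13 | intermediate
23 | lactone-fused thiane S,S-dioxide | CC1=C[C@]2(C)COC(=O)[C@]2(C)[C@H]3[C@@H](C)S(=O)(=O)C[C@@H](C)[C@H]13 | intermediate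
24 | lithium carboxylate (C4 CO2Li, C5 CH2OH) | CC1=C[C@](C)(CO)[C@](C)(C(=O)[O-])[C@H]2[C@@H](C)S(=O)(=O)C[C@@H](C)[C@H]12.[Li+] | intermediate (not isolated)
25 | hydroxy allyl ester | CC1=C[C@](C)(CO)[C@](C)(C(=O)OCC=C)[C@H]2[C@@H](C)S(=O)(=O)C[C@@H](C)[C@H]12 | intermediate
26 | aldehyde allyl ester (C5 CHO) | CC1=C[C@](C)(C=O)[C@](C)(C(=O)OCC=C)[C@H]2[C@@H](C)S(=O)(=O)C[C@@H](C)[C@H]12 | intermediate
27 | 2-(triphenylphosphoranylidene)propanal | CC(C=O)=P(c1ccccc1)(c1ccccc1)c1ccccc1 | starting material
28 | (E)-enal (C5–CH=C(CH3)–CHO) | CC1=C[C@](C)(/C=C(C)/C=O)[C@](C)(C(=O)OCC=C)[C@H]2[C@@H](C)S(=O)(=O)C[C@@H](C)[C@H]12 | intermediate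
29 | diethyl benzylphosphonate | CCOP(=O)(Cc1ccccc1)OCC | starting material
30 | (E,E)-diene allyl ester sulfone | CC1=C[C@](C)(/C=C(C)/C=C/c3ccccc3)[C@](C)(C(=O)OCC=C)[C@H]2[C@@H](C)S(=O)(=O)C[C@@H](C)[C@H]12 | intermediate
31 | 2-chloro sulfone allyl ester | CC1=C[C@](C)(/C=C(C)/C=C/c3ccccc3)[C@](C)(C(=O)OCC=C)[C@H]2[C@@H](C)S(=O)(=O)[C@H](Cl)[C@@H](C)[C@H]12 | intermediate
32 | 2-chloro thiane S,S-dioxide acid (key-step precursor) | CC1=C[C@](C)(/C=C(C)/C=C/c2ccccc2)[C@](C)(C(=O)O)[C@H]2[C@@H](C)S(=O)(=O)[C@H](Cl)[C@@H](C)[C@H]12 | intermediate
33 | episulfone (thiirane S,S-dioxide across C2–C3), potassium carboxylate; the two episulfone carbons are left undefined | CC1=C[C@](C)(/C=C(C)/C=C/c3ccccc3)[C@](C)(C(=O)[O-])[C@H]2C4(C)C(S4(=O)=O)[C@@H](C)[C@H]12.[K+] | intermediate (not isolated)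
34 | 27-nor-zyggomphic acid B | CC1=C[C@](C)(/C=C(C)/C=C/c2ccccc2)[C@](C)(C(=O)O)[C@H]2C(C)=C[C@@H](C)[C@H]12 | target

**Step count and risk**

Total: 22 steps. Longest linear sequence: 21 steps (steps 1–6 and 8–22); step 7 is a one-step side branch.

Least certain steps:

- Step 22 (key step). Most likely problem: slow α′-deprotonation at C3, because the carboxylate on C4 lies next to it, so that 1,2-dehydrochlorination toward C1 or attack of alkoxide on the episulfone competes. Fallback: it sets out from 31, which is treated with KOt-Bu in THF so that the contraction runs on the uncharged ester and gives the allyl ester of the target F1; Pd(PPh3)4 and morpholine then free the acid, and the route is rejoined at 34.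

- Step 2. Most likely problem: slow and weakly selective alcoholysis, because both carbonyl groups sit on quaternary carbons. Fallback: it sets out from 3; methanolysis without alkaloid (MeOH, Et3N) gives racemic 4, one enantiomer is taken out as the crystalline 1-phenylethylammonium salt F2 (the amine as a single enantiomer, whichever crystallises with the (1S,2R)-acid), and acidification rejoins the route at 4.

- Step 8. Most likely problem: proton transfer from the acidic CH2Br group of 12 to enolate 13, which quenches the enolate instead of alkylating it. Fallback: it sets out from 10; the same cuprate addition is followed by trapping with methyl bromoacetate, a weaker carbon acid, to give keto ester F3; LiOH and then acid (which re-closes the lactone) give keto acid F4, and its mixed pivalic anhydride is coupled with the lithium salt of 11; the route is rejoined at 14.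

- Step 11. Most likely problem: over-oxidation, ozone attacking the enol triflate alkene once the isopropenyl group is consumed. Fallback: it sets out from 16; OsO4 (cat.) with N-methylmorpholine N-oxide dihydroxylates only the electron-rich 1,1-disubstituted alkene to give vicinal diol F5, NaIO4 cleaves it, and the route is rejoined at 17, which is reduced as before.

- Step 14. Most likely problem: E2 elimination of the hindered secondary mesylate, or opening of the lactone by the basic sulfide, competing with the second displacement. Fallback: it sets out from 19; a Mitsunobu reaction with thioacetic acid at the primary alcohol gives thioacetate F6, mesylation of the secondary alcohol gives thioacetate mesylate F7, and K2CO3 in degassed MeOH frees the thiolate, which closes the ring; the route is rejoined at 22.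

- Step 18. Most likely problem: sluggish addition of the stabilised ylide to the neopentyl aldehyde, with decomposition on long heating. Fallback: it sets out from 26; a Horner–Wadsworth–Emmons reaction with the sodium salt of triethyl 2-phosphonopropionate gives enoate F8, i-Bu2AlH at −78 °C reduces the conjugated ester (the neopentyl allyl ester on C4 is far less accessible) to allylic alcohol F9, and MnO2 oxidises it; the route is rejoined at 28.

**Further compounds**

F1 | step 22 | allyl ester of 27-nor-zyggomphic acid B | CC1=C[C@](C)(/C=C(C)/C=C/c2ccccc2)[C@](C)(C(=O)OCC=C)[C@H]2C(C)=C[C@@H](C)[C@H]12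
F2 | step 2 | 1-phenylethylammonium salt of 4 (amine drawn without its configuration) | COC(=O)[C@]1(C)CC=CC[C@]1(C)C(=O)[O-].CC([NH3+])c1ccccc1
F3 | step 8 | keto ester (C7a CH2CO2Me, C3a isopropenyl, C7 ketone, fused lactone) | C=C(C)[C@H]1[C@H](CC(=O)OC)C(=O)C[C@]2(C)COC(=O)[C@@]21C
F4 | step 8 | keto acid (C7a CH2CO2H) | C=C(C)[C@H]1[C@H](CC(=O)O)C(=O)C[C@]2(C)COC(=O)[C@@]21C
F5 | step 11 | vicinal diol from dihydroxylation of the isopropenyl group of 16 | CC(O)(CO)[C@H]1[C@H]([C@H](C)C(=O)N3[C@@H](Cc4ccccc4)COC3=O)C(OS(=O)(=O)C(F)(F)F)=C[C@]2(C)COC(=O)[C@@]21C
F6 | step 14 | C2 thioacetate with free C3 alcohol | C[C@H](O)[C@H]1[C@H]([C@H](C)CSC(C)=O)C(C)=C[C@]2(C)COC(=O)[C@@]21C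
F7 | step 14 | C2 thioacetate C3 mesylate | C[C@H](OS(C)(=O)=O)[C@H]1[C@H]([C@H](C)CSC(C)=O)C(C)=C[C@]2(C)COC(=O)[C@@]21C
F8 | step 18 | (E)-enoate (C5–CH=C(CH3)–CO2Et) | CC1=C[C@](C)(/C=C(C)/C(=O)OCC)[C@](C)(C(=O)OCC=C)[C@H]2[C@@H](C)S(=O)(=O)C[C@@H](C)[C@H]12
F9 | step 18 | (E)-allylic alcohol (C5–CH=C(CH3)–CH2OH) | CC1=C[C@](C)(/C=C(C)/CO)[C@](C)(C(=O)OCC=C)[C@H]2[C@@H](C)S(=O)(=O)C[C@@H](C)[C@H]12
A1 | alternative 1 | (E)-3-(tert-butyldimethylsilyloxy)-1-[(2R,5R)-2,5-diphenylpyrrolidin-1-yl]buta-1,3-diene (drawn as one enantiomer of the auxiliary) | C=C(O[Si](C)(C)C(C)(C)C)/C=C/N1[C@@H](c2ccccc2)CC[C@@H]1c1ccccc1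
A2 | alternative 1 | cis-fused enone anhydride (C7 ketone, C7a=C3a) | O=C1C=C[C@@]2(C)C(=O)OC(=O)[C@@]2(C)C1
A3 | alternative 2 | 4-[(tert-butyldimethylsilyloxy)methyl]-3,6-dimethyl-2H-pyran-2-one | Cc1cc(CO[Si](C)(C)C(C)(C)C)c(C)c(=O)o1
A4 | alternative 2 | (E)-5-methylhepta-3,6-dien-2-one, single enantiomer as drawn | CC(=O)/C=C/[C@H](C)C=C
A5 | alternative 2 | endo bridged-lactone cycloadduct (acetyl on C3a, but-3-en-2-yl on C7a, lactone across C4 and C7) | C[C@@]12OC(=O)[C@@](C)(C(CO[Si](C)(C)C(C)(C)C)=C1)[C@@H](C(C)=O)[C@@H]2[C@H](C)C=C
A6 | alternative 3 | C7 allylic alcohol with C5=C6 alkene, C5 silyloxymethyl, C4 methyl ester and ring B in place | O[C@H]1C=C(CO[Si](C)(C)C(C)(C)C)[C@](C)(C(=O)OC)[C@H]2C(C)=C[C@@H](C)[C@H]12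
A7 | alternative 3 | cyclopropane-fused C7 alcohol (CH2 across C5 and C6 on the hydroxyl face) | O[C@H]1[C@H]3C[C@@]3(CO[Si](C)(C)C(C)(C)C)[C@](C)(C(=O)OC)[C@H]2C(C)=C[C@@H](C)[C@H]12
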